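**Retrosynthetic overview** (ring: C1 = CHOH, C2=C3, C4, C5 = C(OH)R, C6; side chain C1′–C16′ counted from C5)
1. The C28 target is cut in the side chain between C7′ and C8′ into a C13 ring half (primary iodide, free diol) and a C15 aryl‑olefin half (terminal diene); they are joined last, in one pot, by hydroboration and B‑alkyl Suzuki–Miyaura sp3–sp3 coupling.
2. Enabling feature: the unbranched (CH2)11 tether C1′–C11′ between ring carbon C5 and the C12′=C13′ (Z)‑olefin. C7′ and C8′ are plain primary CH2 groups, seven bonds from C5 and four from C12′, so one half can end in C7′–I and the other in the only monosubstituted olefin (C8′=C9′). Boron at C8′ keeps that carbon polar, avoiding a 5‑hexenyl‑type radical that would cyclise onto C12′=C13′.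
3. Ring half: from a tertiary homoallylic cyclohexenol by iodocarbonation (the bridging carbonate forces C1–O cis to C5–O), E2 elimination to C2=C3, methanolysis and Cl→I exchange.
4. The only ring formed is the cyclohexene, by an enantioselective Diels–Alder reaction of butadiene with 2‑bromoacrolein (sets C5). The adduct is converted to a spiro‑epoxide, which a 6‑chlorohexyl Grignard reagent opens (C1′–C2′ bond).
5. Aryl‑olefin half: salt‑free (Z)‑selective Wittig reaction of the 4‑phenylbutyl ylide with pent‑4‑enal; the phenyl ring is bought.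

Key step: step 11

Assumption: the (S)‑tryptophan‑derived oxazaborolidine is taken to shield the same face of 2‑bromoacrolein toward buta‑1,3‑diene as toward cyclopentadiene, which corresponds to the (R)‑configured adduct; if the sense is the opposite, the (R)‑tryptophan‑derived catalyst is used and nothing else changes.

**Step 1**
Reactants: 1 acrolein (prop‑2‑enal)
Product: 3 2‑bromoprop‑2‑enal (2‑bromoacrolein), via 2,3‑dibromopropanal 2 (not isolated)
Conditions: Br2, CH2Cl2, −78 → 0 °C; then Et3N, 0 °C
Reagents that add atoms: bromine, BrBr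
Why: Bromination of the enal C=C followed by Et3N‑induced E1cB loss of HBr from the 2,3‑dibromide (bromination–dehydrobromination) is the standard preparation of α‑bromo enals; no stereocentre is formed.

**Step 2**
Reactants: 3 2‑bromoacrolein; 4 buta‑1,3‑diene
Product: 5 (1R)‑1‑bromocyclohex‑3‑ene‑1‑carbaldehyde
Conditions: 4 (5 equiv), (S)‑N‑tosyltryptophan‑derived B‑butyl‑1,3,2‑oxazaborolidin‑5‑one (10 mol %), CH2Cl2, −78 → −40 °C
Reagents that add atoms: none
Why: Catalytic enantioselective Diels–Alder reaction: the boron binds the formyl oxygen of s‑cis 2‑bromoacrolein, the indole ring shields one π‑face and butadiene adds to the other, so the [4+2] cycloaddition closes the cyclohexene and sets the bromine‑bearing quaternary carbon (the later ring carbon C5) under catalyst control.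

**Step 3**
Reactants: 5 (1R)‑1‑bromocyclohex‑3‑ene‑1‑carbaldehyde
Product: 7 (3S)‑1‑oxaspiro[2.5]oct‑5‑ene, via bromohydrin 6 (not isolated)
Conditions: NaBH4, MeOH, 0 °C; then K2CO3, rt
Reagents that add atoms: none
Why: Chemoselective NaBH4 reduction of the aldehyde followed by intramolecular Williamson (3‑exo‑tet) closure of the bromohydrin: the primary alkoxide displaces the tertiary bromide from the rear, so C–O replaces C–Br with inversion and the configuration of the spiro carbon follows from that of 5.

**Step 4**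
Reactants: 7 (3S)‑1‑oxaspiro[2.5]oct‑5‑ene; 8 1‑bromo‑6‑chlorohexane
Product: 10 (1S)‑1‑(7‑chloroheptyl)cyclohex‑3‑en‑1‑ol, via Grignard reagent 9 (not isolated)
Conditions: 8, Mg, THF, rt; then 7, CuI (10 mol %), THF, −30 → 0 °C; aq NH4Cl
Reagents that add atoms: none
Why: Copper‑catalysed SN2 opening of a 2,2‑disubstituted epoxide by a Grignard reagent occurs at the unhindered CH2 terminus, so the C–O bond at the quaternary carbon is untouched and its configuration is retained; magnesium inserts selectively into the C–Br bond of 8.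

**Step 5**
Reactants: 10 (1S)‑1‑(7‑chloroheptyl)cyclohex‑3‑en‑1‑ol
Product: 13 (1S,5S,6S)‑1‑(7‑chloroheptyl)‑6‑iodo‑2,4‑dioxabicyclo[3.3.1]nonan‑3‑one (iodine anti to the carbonate bridge), via lithium alkoxide 11 (not isolated), via lithium carbonate 12 (not isolated)
Conditions: n‑BuLi, THF, −78 °C; CO2 (1 atm), −78 → 0 °C; I2, 0 °C → rt; aq Na2S2O3
Reagents that add atoms: carbon dioxide, O=C=O; iodine, II
Why: Cardillo iodocarbonation (iodocyclisation of a homoallylic lithium carbonate): the axial carbonate oxygen opens the iodonium ion at the nearer olefinic carbon to give the six‑membered cyclic carbonate, so the new secondary C–O bond is forced cis to the tertiary C–O bond by the 1,3‑diaxial bridge and iodine enters anti on the neighbouring carbon (substrate control through the ring).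

**Step 6**
Reactants: 13 (1S,5S,6S)‑1‑(7‑chloroheptyl)‑6‑iodo‑2,4‑dioxabicyclo[3.3.1]nonan‑3‑one
Product: 14 (1S,5S)‑1‑(7‑chloroheptyl)‑2,4‑dioxabicyclo[3.3.1]non‑6‑en‑3‑one
Conditions: DBU, toluene, 80 °C
Reagents that add atoms: none
Why: E2 dehydroiodination with DBU, as in the elimination of iodolactones: the axial iodine has an antiperiplanar hydrogen only on the CH2 carbon remote from oxygen (the hydrogen on the carbonate‑bearing carbon is equatorial), so the olefin forms regioselectively next to the secondary C–O bond and no stereocentre is changed.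

**Step 7**
Reactants: 14 (1S,5S)‑1‑(7‑chloroheptyl)‑2,4‑dioxabicyclo[3.3.1]non‑6‑en‑3‑one
Product: 15 (1S,5S)‑5‑(7‑chloroheptyl)cyclohex‑2‑ene‑1,5‑diol
Conditions: K2CO3 (cat.), MeOH, rt
Reagents that add atoms: none
Why: Base‑catalysed transesterification (methanolysis) of the cyclic carbonate cleaves only C(=O)–O bonds, so both carbinol centres keep their configuration and the cis‑1,3‑diol is released.

**Step 8**
Reactants: 15 (1S,5S)‑5‑(7‑chloroheptyl)cyclohex‑2‑ene‑1,5‑diol
Product: 16 (1S,5S)‑5‑(7‑iodoheptyl)cyclohex‑2‑ene‑1,5‑diol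
Conditions: NaI, butan‑2‑one, reflux
Reagents that add atoms: sodium iodide, [Na+].[I-]
Why: Finkelstein halide exchange: SN2 displacement at the primary C–Cl bond by iodide, driven by precipitation of NaCl; the hydroxyl groups, the olefin and both stereocentres are not involved.

**Step 9**
Reactants: 17 (4‑bromobutyl)benzene
Product: 18 triphenyl(4‑phenylbutyl)phosphonium bromide
Conditions: PPh3, MeCN, reflux
Reagents that add atoms: triphenylphosphine, c1ccc(cc1)P(c1ccccc1)c1ccccc1
Why: SN2 quaternisation of triphenylphosphine by a primary alkyl bromide gives the phosphonium salt.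

**Step 10**
Reactants: 18 triphenyl(4‑phenylbutyl)phosphonium bromide; 19 pent‑4‑enal
Product: 21 [(4Z)‑nona‑4,8‑dien‑1‑yl]benzene, via phosphonium ylide 20 (not isolated)
Conditions: NaHMDS, THF, 0 °C; then 19, −78 °C → rt
Reagents that add atoms: none
Why: Wittig olefination of a non‑stabilised ylide under lithium‑salt‑free conditions: kinetically controlled formation of the cis‑oxaphosphetane gives the (Z)‑olefin, and the terminal vinyl group of 19 is inert.

**Step 11**
Reactants: 16 (1S,5S)‑5‑(7‑iodoheptyl)cyclohex‑2‑ene‑1,5‑diol; 21 [(4Z)‑nona‑4,8‑dien‑1‑yl]benzene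
Product: 23 (1S,5S)‑5‑[(12Z)‑16‑phenylhexadec‑12‑en‑1‑yl]cyclohex‑2‑ene‑1,5‑diol, via B‑alkyl‑9‑BBN 22 (not isolated)
Conditions: 21 (1.5 equiv), 9‑BBN‑H (1.45 equiv), THF, 0 °C → rt; then 16 (1.0 equiv), Pd(OAc)2 (5 mol %), PCy3 (10 mol %), K3PO4·H2O (2 equiv), THF, rt
Reagents that add atoms: none
Why: Anti‑Markovnikov hydroboration of the monosubstituted C8′=C9′ vinyl group of 21 by 9‑BBN (terminal olefins react far faster than the cis‑disubstituted C12′=C13′ olefin) gives the primary alkylborane 22, whose hydroxide‑activated borate then couples with the primary iodide 16 by SN2‑type oxidative addition of Pd(0)/PCy3 to C7′–I, boron‑to‑palladium transfer of the primary alkyl group and reductive elimination to the C7′–C8′ bond. The closest known reaction type is the Pd/PCy3‑catalysed room‑temperature B‑alkyl Suzuki–Miyaura coupling of primary alkyl halides that carry β‑hydrogens with 9‑alkyl‑9‑BBN reagents. No ring is closed and no stereocentre is formed; C1, C5 and the (Z)‑olefin lie at least four bonds from the reacting carbons and are carried through unchanged. The selectivity needed is chemoselectivity: the bulky electron‑rich PCy3 favours reductive elimination over β‑hydride elimination, the polar pathway at both carbons avoids the 5‑exo cyclisation that a C8′ radical would undergo onto C12′=C13′, and no B–H remains after the hydroboration, so the cyclohexene olefin and the free hydroxyls of 16 do not react with boron. The unactivated secondary allylic and tertiary hydroxyls are poor leaving groups toward Pd(0) at room temperature and the aqueous phosphate holds the borane as its borate, so the diol should need no protection.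

**Compound list**
1 | acrolein (prop‑2‑enal) | C=CC=O | starting material
2 | 2,3‑dibromopropanal (racemic) | O=CC(Br)CBr | intermediate (not isolated)
3 | 2‑bromoprop‑2‑enal (2‑bromoacrolein) | C=C(Br)C=O | intermediate
4 | buta‑1,3‑diene | C=CC=C | starting material
5 | (1R)‑1‑bromocyclohex‑3‑ene‑1‑carbaldehyde | O=C[C@]1(Br)CC=CCC1 | intermediate
6 | [(1R)‑1‑bromocyclohex‑3‑en‑1‑yl]methanol (bromohydrin) | OC[C@]1(Br)CC=CCC1 | intermediate (not isolated)
7 | (3S)‑1‑oxaspiro[2.5]oct‑5‑ene | C1O[C@@]12CC=CCC2 | intermediate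
8 | 1‑bromo‑6‑chlorohexane | ClCCCCCCBr | starting material
9 | (6‑chlorohexyl)magnesium bromide | ClCCCCCC[Mg]Br | intermediate (not isolated)
10 | (1S)‑1‑(7‑chloroheptyl)cyclohex‑3‑en‑1‑ol | O[C@]1(CCCCCCCCl)CC=CCC1 | intermediate
11 | lithium (1S)‑1‑(7‑chloroheptyl)cyclohex‑3‑en‑1‑olate | [Li]O[C@]1(CCCCCCCCl)CC=CCC1 | intermediate (not isolated)
12 | lithium (1S)‑1‑(7‑chloroheptyl)cyclohex‑3‑en‑1‑yl carbonate | [Li+].[O-]C(=O)O[C@]1(CCCCCCCCl)CC=CCC1 | intermediate (not isolated)
13 | (1S,5S,6S)‑1‑(7‑chloroheptyl)‑6‑iodo‑2,4‑dioxabicyclo[3.3.1]nonan‑3‑one | O=C1O[C@]2(CCCCCCCCl)C[C@H](O1)[C@@H](I)CC2 | intermediate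
14 | (1S,5S)‑1‑(7‑chloroheptyl)‑2,4‑dioxabicyclo[3.3.1]non‑6‑en‑3‑one | O=C1O[C@]2(CCCCCCCCl)C[C@H](O1)C=CC2 | intermediate
15 | (1S,5S)‑5‑(7‑chloroheptyl)cyclohex‑2‑ene‑1,5‑diol | O[C@@H]1C=CC[C@@](O)(CCCCCCCCl)C1 | intermediate
16 | (1S,5S)‑5‑(7‑iodoheptyl)cyclohex‑2‑ene‑1,5‑diol | O[C@@H]1C=CC[C@@](O)(CCCCCCCI)C1 | intermediate
17 | (4‑bromobutyl)benzene | BrCCCCc1ccccc1 | starting material
18 | triphenyl(4‑phenylbutyl)phosphonium bromide | [Br-].c1ccccc1CCCC[P+](c1ccccc1)(c1ccccc1)c1ccccc1 | intermediate
19 | pent‑4‑enal | C=CCCC=O | starting material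
20 | triphenyl(4‑phenylbutylidene)phosphorane (ylide) | c1ccccc1CCCC=P(c1ccccc1)(c1ccccc1)c1ccccc1 | intermediate (not isolated)
21 | [(4Z)‑nona‑4,8‑dien‑1‑yl]benzene | C=CCC/C=C\CCCc1ccccc1 | intermediate
22 | 9‑[(5Z)‑9‑phenylnon‑5‑en‑1‑yl]‑9‑borabicyclo[3.3.1]nonane | C(CCC/C=C\CCCc1ccccc1)B1C2CCCC1CCC2 | intermediate (not isolated)
23 | (1S,5S)‑5‑[(12Z)‑16‑phenylhexadec‑12‑en‑1‑yl]cyclohex‑2‑ene‑1,5‑diol | O[C@@H]1C=CC[C@@](O)(CCCCCCCCCCC/C=C\CCCc2ccccc2)C1 | target

**Step count:** 11 steps in total; longest linear sequence 9 steps (steps 1–8 and 11).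

**Steps most likely to fail**

Step 11. Transmetalation from boron may be slower than β‑hydride elimination of the alkylpalladium iodide, or Pd(0) assisted by the borane may ionise the allylic C1–O bond and erode that stereocentre. The fallback makes the same bond with copper and magnesium instead of palladium and boron. It sets out from 21: the borane 22 is oxidised (NaOH, H2O2) to (5Z)‑9‑phenylnon‑5‑en‑1‑ol F1, which CBr4/PPh3 converts into [(4Z)‑9‑bromonon‑4‑en‑1‑yl]benzene F2, and magnesium in THF then gives [(5Z)‑9‑phenylnon‑5‑en‑1‑yl]magnesium bromide F3. Iodide 16 is converted with i‑PrMgCl (2 equiv, −30 °C) into its bis(chloromagnesium) alkoxide F4, and F3 is coupled with F4 under Li2CuCl4 catalysis (THF/NMP, 0 °C; Kochi–Cahiez alkyl–alkyl coupling). Aqueous NH4Cl returns the route at 23.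

Step 2. The poorly reactive, gaseous diene may polymerise or react through the uncatalysed background pathway, so that facial discrimination is lost. The fallback replaces the catalysed cycloaddition by a reagent‑controlled epoxidation and sets out from 4. Thermal Diels–Alder reaction with methyl propiolate (sealed tube, 120 °C) gives methyl cyclohexa‑1,4‑diene‑1‑carboxylate F5, and DIBAL‑H reduces it to (cyclohexa‑1,4‑dien‑1‑yl)methanol F6. Sharpless asymmetric epoxidation (Ti(OiPr)4, L‑(+)‑diethyl tartrate, t‑BuOOH, 4 Å MS, CH2Cl2, −20 °C) epoxidises only the allylic olefin to [(1S,6S)‑7‑oxabicyclo[4.1.0]hept‑3‑en‑1‑yl]methanol F7. DIBAL‑H delivers hydride to the secondary epoxide carbon to give (1S)‑1‑(hydroxymethyl)cyclohex‑3‑en‑1‑ol F8; TsCl/pyridine gives the primary tosylate F9, and NaH in THF closes it to 7, where the route is rejoined.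

Step 5. Incomplete carboxylation of the hindered tertiary alkoxide may let the alkoxide itself open the iodonium ion (iodoetherification to a 7‑oxabicyclo[2.2.1]heptane) or leave 10 unchanged. The fallback uses hydroxyl‑directed epoxidation and selenium chemistry instead of halocyclisation and sets out from 10. VO(acac)2/t‑BuOOH gives the epoxide syn to the hydroxyl, (1S,3S,6R)‑3‑(7‑chloroheptyl)‑7‑oxabicyclo[4.1.0]heptan‑3‑ol F10. PhSeNa (from (PhSe)2/NaBH4, EtOH) should open it trans‑diaxially at the epoxide carbon remote from the CH2 that links the two oxygenated carbons (Fürst–Plattner control with the alkyl chain equatorial), giving (1S,3S,4S)‑1‑(7‑chloroheptyl)‑4‑(phenylselanyl)cyclohexane‑1,3‑diol F11. H2O2 gives the selenoxide F12, whose syn‑elimination away from the carbinol carbon gives 15 directly, so that 13 and 14 are bypassed.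

**Further compounds**
F1 | step 11 | (5Z)‑9‑phenylnon‑5‑en‑1‑ol | OCCCC/C=C\CCCc1ccccc1
F2 | step 11 | [(4Z)‑9‑bromonon‑4‑en‑1‑yl]benzene | BrCCCC/C=C\CCCc1ccccc1
F3 | step 11 | [(5Z)‑9‑phenylnon‑5‑en‑1‑yl]magnesium bromide | Br[Mg]CCCC/C=C\CCCc1ccccc1
F4 | step 11 | bis(chloromagnesium) alkoxide of 16 | Cl[Mg]O[C@@H]1C=CC[C@@](O[Mg]Cl)(CCCCCCCI)C1
F5 | step 2 | methyl cyclohexa‑1,4‑diene‑1‑carboxylate | COC(=O)C1=CCC=CC1
F6 | step 2 | (cyclohexa‑1,4‑dien‑1‑yl)methanol | OCC1=CCC=CC1
F7 | step 2 | [(1S,6S)‑7‑oxabicyclo[4.1.0]hept‑3‑en‑1‑yl]methanol | OC[C@]12O[C@H]1CC=CC2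
F8 | step 2 | (1S)‑1‑(hydroxymethyl)cyclohex‑3‑en‑1‑ol | OC[C@@]1(O)CC=CCC1
F9 | step 2 | [(1S)‑1‑hydroxycyclohex‑3‑en‑1‑yl]methyl 4‑methylbenzenesulfonate | Cc1ccc(cc1)S(=O)(=O)OC[C@@]1(O)CC=CCC1
F10 | step 5 | (1S,3S,6R)‑3‑(7‑chloroheptyl)‑7‑oxabicyclo[4.1.0]heptan‑3‑ol | O[C@]1(CCCCCCCCl)C[C@@H]2O[C@@H]2CC1
F11 | step 5 | (1S,3S,4S)‑1‑(7‑chloroheptyl)‑4‑(phenylselanyl)cyclohexane‑1,3‑diol | O[C@@H]1[C@@H]([Se]c2ccccc2)CC[C@@](O)(CCCCCCCCl)C1
F12 | step 5 | selenoxide of F11 (mixture at selenium) | O[C@@H]1[C@@H]([Se](=O)c2ccccc2)CC[C@@](O)(CCCCCCCCl)C1
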